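**Retrosynthetic overview**

1. Balanophonin is a (2R,3S)-2,3-dihydrobenzofuran, numbered O1, C2 (guaiacyl ring), C3 (CH2OH), C3a–C7a (ring B, propenal on C5, OMe on C7). The enal is cut first at C5 (Heck coupling of a C5 bromide); the MOM and TBS groups come off last.
2. Feature carrying the strategy: C3 is bonded to ring B ortho to the phenolic oxygen O1, so O1–C7a–C3a–C3 is a four-atom ortho-quinone methide, and C2 with its guaiacyl ring is a one-carbon sulfonium benzylide. Both C2–C3 and O1–C2 are cut ([4+1]).
3. Quinone methide precursor: ortho-hydroxybenzyl sulfone 5, from 5-bromo-2-hydroxy-3-methoxybenzaldehyde by methylenation, dihydroxylation, primary silylation and sulfinate substitution.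
4. Ylide precursor: thiolanium salt 13, from MOM-protected vanillyl bromide and (2R,5R)-2,5-dimethylthiolane (made from (2S,5S)-hexane-2,5-diol).
5. Ring order: both benzene rings are bought; the only ring formed is the dihydrofuran ring, in step 10.

Key step: step 10

Assumption: the benzylide of the (2R,5R)-thiolane is taken to react with the quinone methide on the same face of the ylide carbon that it uses toward aromatic aldehydes in epoxidation; on that basis the (2R,5R)-sulfide is the enantiomer that leads to (2R) at C2, and the route is written with it.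

**Route**

Step 1
Reactants: 1 5-bromo-2-hydroxy-3-methoxybenzaldehyde
Product: 2 4-bromo-2-methoxy-6-vinylphenol
Conditions: Ph3PCH3Br (2.5 equiv), KOtBu (2.5 equiv), THF, 0 °C → rt
Reagents that add atoms: methyltriphenylphosphonium bromide, C[P+](c1ccccc1)(c1ccccc1)c1ccccc1.[Br-]
Why: Wittig methylenation; the first equivalent of base is taken up by the phenol and the phenoxide aldehyde should still olefinate, as salicylaldehydes do.

Step 2
Reactants: 2 4-bromo-2-methoxy-6-vinylphenol
Product: 3 1-(5-bromo-2-hydroxy-3-methoxyphenyl)ethane-1,2-diol (racemic)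
Conditions: K2OsO4·2H2O (1 mol %), NMO, acetone/H2O (4:1), rt
Reagents that add atoms: N-methylmorpholine N-oxide, C[N+]1([O-])CCOCC1; water, O
Why: Catalytic osmium tetroxide syn-dihydroxylation of an electron-rich styrene with amine oxide as reoxidant; the racemate suffices because this carbinol carbon becomes planar in step 10.

Step 3
Reactants: 3 1-(5-bromo-2-hydroxy-3-methoxyphenyl)ethane-1,2-diol
Product: 4 4-bromo-2-[2-(tert-butyldimethylsilyloxy)-1-hydroxyethyl]-6-methoxyphenol (racemic)
Conditions: TBSCl (1.05 equiv), imidazole (2 equiv), CH2Cl2, 0 °C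
Reagents that add atoms: tert-butyldimethylsilyl chloride, CC(C)(C)[Si](C)(C)Cl
Why: Sterically controlled monosilylation; the primary hydroxyl should react well before the secondary benzylic hydroxyl and the phenol, which is flanked by OMe and the side chain.

Step 4
Reactants: 4 4-bromo-2-[2-(tert-butyldimethylsilyloxy)-1-hydroxyethyl]-6-methoxyphenol
Product: 5 4-bromo-2-[2-(tert-butyldimethylsilyloxy)-1-(4-methylphenylsulfonyl)ethyl]-6-methoxyphenol (racemic)
Conditions: p-TolSO2H (2 equiv), 4 Å molecular sieves, CH2Cl2, rt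
Reagents that add atoms: p-toluenesulfinic acid, Cc1ccc(S(=O)O)cc1
Why: Acid-promoted ionisation of the ortho-hydroxybenzylic alcohol and S-alkylation of the sulfinate, the usual way to 2-(1-tosylalkyl)phenols; the weak acid in dry CH2Cl2 should spare the primary silyl ether.

Step 5
Reactants: 6 (2S,5S)-hexane-2,5-diol
Product: 7 (2S,5S)-hexane-2,5-diyl dimethanesulfonate
Conditions: MsCl (2.4 equiv), Et3N, CH2Cl2, 0 °C
Reagents that add atoms: methanesulfonyl chloride, CS(=O)(=O)Cl
Why: O-sulfonylation leaves both C–O bonds untouched, so both centres are retained.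

Step 6
Reactants: 7 (2S,5S)-hexane-2,5-diyl dimethanesulfonate
Product: 9 (2R,5R)-2,5-dimethylthiolane, via mesyloxy thiolate 8 (not isolated)
Conditions: Na2S·9H2O (1.2 equiv), EtOH, rt
Reagents that add atoms: sodium sulfide, [Na+].[Na+].[S-2]
Why: Two successive SN2 displacements by sulfur, the second a 5-exo-tet closure, invert both centres and should give the trans (2R,5R) thiolane.

Step 7
Reactants: 10 vanillyl alcohol (4-(hydroxymethyl)-2-methoxyphenol)
Product: 11 [3-methoxy-4-(methoxymethoxy)phenyl]methanol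
Conditions: MOMCl (1.1 equiv), K2CO3, acetone, 0 °C → rt
Reagents that add atoms: chloromethyl methyl ether, COCCl
Why: Williamson-type O-alkylation; carbonate deprotonates only the phenol, so the benzylic alcohol should stay free.

Step 8
Reactants: 11 [3-methoxy-4-(methoxymethoxy)phenyl]methanol
Product: 12 4-(bromomethyl)-2-methoxy-1-(methoxymethoxy)benzene
Conditions: CBr4, PPh3, CH2Cl2, 0 °C; used without storage
Reagents that add atoms: carbon tetrabromide, BrC(Br)(Br)Br
Why: Appel bromination under neutral conditions, which the MOM acetal tolerates.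

Step 9
Reactants: 12 4-(bromomethyl)-2-methoxy-1-(methoxymethoxy)benzene; 9 (2R,5R)-2,5-dimethylthiolane
Product: 13 (2R,5R)-1-[3-methoxy-4-(methoxymethoxy)benzyl]-2,5-dimethylthiolan-1-ium tetrafluoroborate
Conditions: AgBF4 (1.0 equiv), 9 (1.2 equiv), CH2Cl2, 0 °C → rt, dark
Reagents that add atoms: silver tetrafluoroborate, [Ag+].F[B-](F)(F)F
Why: S-benzylation of the sulfide driven by precipitation of AgBr; the twofold symmetry of the sulfide makes its two lone pairs equivalent, so a single sulfonium salt should form.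

Step 10
Reactants: 5 4-bromo-2-[2-(tert-butyldimethylsilyloxy)-1-(4-methylphenylsulfonyl)ethyl]-6-methoxyphenol; 13 (2R,5R)-1-[3-methoxy-4-(methoxymethoxy)benzyl]-2,5-dimethylthiolan-1-ium tetrafluoroborate
Product: 17 (2R,3S)-5-bromo-3-[(tert-butyldimethylsilyloxy)methyl]-7-methoxy-2-[3-methoxy-4-(methoxymethoxy)phenyl]-2,3-dihydro-1-benzofuran, via sulfonium benzylide 14 (not isolated), via ortho-quinone methide 15 (not isolated), via anti betaine 16 (not isolated)
Conditions: Cs2CO3 (3 equiv), 13 (1.5 equiv), CH2Cl2, 0 °C → rt, 5 added over 6 h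
Reagents that add atoms: none
Why: Proposed new method: Cs2CO3 converts 5 into its phenoxide, which expels p-toluenesulfinate by 1,4-elimination to give ortho-quinone methide 15, and converts 13 into benzylide 14; the ylide carbon adds to the methide carbon (conjugate addition, C2–C3), ring B rearomatises to the phenoxide–sulfonium betaine 16, and the phenoxide oxygen displaces the thiolane at C2 (O1–C2). The closest known reactions are the [4+1] annulation of ortho-quinone methides from 2-(1-tosylalkyl)phenols with carbonyl-stabilised sulfonium ylides to trans-2,3-dihydrobenzofurans and the asymmetric epoxidation of aldehydes with benzylides of this thiolane; what is new is the union of a chiral semi-stabilised benzylide with an alkyl-substituted quinone methide. The dihydrofuran ring closes by 5-exo-tet SN2 substitution with inversion at C2, and sulfide 9 is released for reuse. C2 is controlled by the twofold-symmetric thiolane: the ylide should react in the conformer with its aryl group turned away from the ring and on the face remote from the methyl group that is cis to the ylide carbon, which after the inverting ring closure corresponds to (2R). C3 is set in the same C–C bond formation relative to C2, the anti betaine with the aryl and CH2OTBS groups apart leading to the trans (2R,3S) ring. The step needs C–C bond formation to outrun the hydrogen shift of 15 to the enol ether styrene and the O-benzylation of the phenoxide by 13, which the unhindered monosubstituted methide terminus, the slow addition of 5 and the excess of 13 should secure.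

Step 11
Reactants: 17 (2R,3S)-5-bromo-3-[(tert-butyldimethylsilyloxy)methyl]-7-methoxy-2-[3-methoxy-4-(methoxymethoxy)phenyl]-2,3-dihydro-1-benzofuran; 18 acrolein diethyl acetal (3,3-diethoxyprop-1-ene)
Product: 20 (E)-3-[(2R,3S)-3-[(tert-butyldimethylsilyloxy)methyl]-7-methoxy-2-[3-methoxy-4-(methoxymethoxy)phenyl]-2,3-dihydro-1-benzofuran-5-yl]prop-2-enal, via diethyl acetal 19 (not isolated)
Conditions: Pd(OAc)2 (5 mol %), nBu4NOAc, K2CO3, KCl, DMF, 90 °C; then PPTS, acetone/H2O, rt
Reagents that add atoms: water, O (supplies the aldehyde oxygen on acetal hydrolysis)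
Why: Mizoroki–Heck coupling under phosphine-free ammonium-salt conditions: oxidative addition of the C5 bromide to zerovalent palladium, alkene insertion and β-hydride elimination toward the benzylic hydrogen should give the (E)-cinnamyl acetal 19, whose allylic acetal hydrolyses under acid mild enough to keep the TBS ether and the MOM acetal.

Step 12
Reactants: 20 (E)-3-[(2R,3S)-3-[(tert-butyldimethylsilyloxy)methyl]-7-methoxy-2-[3-methoxy-4-(methoxymethoxy)phenyl]-2,3-dihydro-1-benzofuran-5-yl]prop-2-enal
Product: 21 balanophonin, (E)-3-[(2R,3S)-2-(4-hydroxy-3-methoxyphenyl)-3-(hydroxymethyl)-7-methoxy-2,3-dihydro-1-benzofuran-5-yl]prop-2-enal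
Conditions: 3 M aq. HCl, THF, 40 °C
Reagents that add atoms: none
Why: Acid hydrolysis of the aryl MOM acetal and the primary silyl ether; neither stereocentre carries an acidic hydrogen, and the mild temperature should keep the C2–O1 benzylic ether from ionising.

**Compound list**

1 | 5-bromo-2-hydroxy-3-methoxybenzaldehyde | COc1cc(Br)cc(C=O)c1O | starting material
2 | 4-bromo-2-methoxy-6-vinylphenol | COc1cc(Br)cc(C=C)c1O | intermediate
3 | 1-(5-bromo-2-hydroxy-3-methoxyphenyl)ethane-1,2-diol (racemic) | COc1cc(Br)cc(C(O)CO)c1O | intermediate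
4 | 4-bromo-2-[2-(tert-butyldimethylsilyloxy)-1-hydroxyethyl]-6-methoxyphenol (racemic) | COc1cc(Br)cc(C(O)CO[Si](C)(C)C(C)(C)C)c1O | intermediate
5 | 4-bromo-2-[2-(tert-butyldimethylsilyloxy)-1-(4-methylphenylsulfonyl)ethyl]-6-methoxyphenol (racemic) | COc1cc(Br)cc(C(CO[Si](C)(C)C(C)(C)C)S(=O)(=O)c2ccc(C)cc2)c1O | intermediate
6 | (2S,5S)-hexane-2,5-diol | C[C@H](O)CC[C@H](C)O | starting material
7 | (2S,5S)-hexane-2,5-diyl dimethanesulfonate | C[C@H](OS(C)(=O)=O)CC[C@H](C)OS(C)(=O)=O | intermediate
8 | sodium (2R,5S)-5-(methanesulfonyloxy)hexane-2-thiolate | C[C@@H]([S-])CC[C@H](C)OS(C)(=O)=O.[Na+] | intermediate (not isolated)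
9 | (2R,5R)-2,5-dimethylthiolane | C[C@@H]1CC[C@@H](C)S1 | intermediate
10 | vanillyl alcohol | COc1cc(CO)ccc1O | starting material
11 | [3-methoxy-4-(methoxymethoxy)phenyl]methanol | COCOc1ccc(CO)cc1OC | intermediate
12 | 4-(bromomethyl)-2-methoxy-1-(methoxymethoxy)benzene | COCOc1ccc(CBr)cc1OC | intermediate
13 | (2R,5R)-1-[3-methoxy-4-(methoxymethoxy)benzyl]-2,5-dimethylthiolan-1-ium tetrafluoroborate | C[C@@H]1CC[C@@H](C)[S+]1Cc1ccc(OCOC)c(OC)c1.F[B-](F)(F)F | intermediate
14 | (2R,5R)-2,5-dimethylthiolan-1-ium-1-yl [3-methoxy-4-(methoxymethoxy)phenyl]methanide | C[C@@H]1CC[C@@H](C)[S+]1[CH-]c1ccc(OCOC)c(OC)c1 | intermediate (not isolated)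
15 | (6E)-4-bromo-6-[2-(tert-butyldimethylsilyloxy)ethylidene]-2-methoxycyclohexa-2,4-dien-1-one | COC1=CC(Br)=C/C(=C\CO[Si](C)(C)C(C)(C)C)C1=O | intermediate (not isolated)
16 | 4-bromo-2-[(1S,2S)-3-(tert-butyldimethylsilyloxy)-1-[(2R,5R)-2,5-dimethylthiolan-1-ium-1-yl]-1-[3-methoxy-4-(methoxymethoxy)phenyl]propan-2-yl]-6-methoxyphenolate | COc1cc([C@H]([C@H](CO[Si](C)(C)C(C)(C)C)c2cc(Br)cc(OC)c2[O-])[S+]3[C@H](C)CC[C@H]3C)ccc1OCOC | intermediate (not isolated)
17 | (2R,3S)-5-bromo-3-[(tert-butyldimethylsilyloxy)methyl]-7-methoxy-2-[3-methoxy-4-(methoxymethoxy)phenyl]-2,3-dihydro-1-benzofuran | COc1cc([C@@H]2Oc3c(OC)cc(Br)cc3[C@H]2CO[Si](C)(C)C(C)(C)C)ccc1OCOC | intermediate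
18 | acrolein diethyl acetal (3,3-diethoxyprop-1-ene) | C=CC(OCC)OCC | starting material
19 | (2R,3S)-3-[(tert-butyldimethylsilyloxy)methyl]-5-[(E)-3,3-diethoxyprop-1-enyl]-7-methoxy-2-[3-methoxy-4-(methoxymethoxy)phenyl]-2,3-dihydro-1-benzofuran | COc1cc([C@@H]2Oc3c(OC)cc(/C=C/C(OCC)OCC)cc3[C@H]2CO[Si](C)(C)C(C)(C)C)ccc1OCOC | intermediate (not isolated)
20 | (E)-3-[(2R,3S)-3-[(tert-butyldimethylsilyloxy)methyl]-7-methoxy-2-[3-methoxy-4-(methoxymethoxy)phenyl]-2,3-dihydro-1-benzofuran-5-yl]prop-2-enal | COc1cc([C@@H]2Oc3c(OC)cc(/C=C/C=O)cc3[C@H]2CO[Si](C)(C)C(C)(C)C)ccc1OCOC | intermediate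
21 | balanophonin, (E)-3-[(2R,3S)-2-(4-hydroxy-3-methoxyphenyl)-3-(hydroxymethyl)-7-methoxy-2,3-dihydro-1-benzofuran-5-yl]prop-2-enal | COc1cc([C@@H]2Oc3c(OC)cc(/C=C/C=O)cc3[C@H]2CO)ccc1O | target

**Step count**

Total: 12 steps. Longest linear sequence: 7 steps (steps 1, 2, 3, 4, 10, 11, 12, from 1 to 21).

**Steps most likely to fail**

1. Step 10 (the proposed new method). Three processes threaten it: hydrogen shift in the quinone methide to the enol ether styrene, followed by closure to a benzofuran; O-benzylation of the phenoxide, or S-benzylation of the liberated sulfinate, by the electron-rich sulfonium salt; and insufficient facial discrimination at the ylide carbon or leakage between anti and syn betaines, which would lower the enantiomeric and trans purity. The fallback uses a known enantioselective carbenoid C–H insertion, sets out from 2 and 12, and returns at 17. O-Alkylation of phenol 2 with bromide 12 (K2CO3, DMF) would give the benzyl ether styrene F1. Hydroboration and oxidation (9-BBN, THF; then NaOH, H2O2) would give the primary alcohol F2, oxidation (TEMPO, PhI(OAc)2, MeCN/H2O) the arylacetic acid F3, and methylation (MeI, K2CO3, DMF) the methyl arylacetate F4. Diazo transfer (4-acetamidobenzenesulfonyl azide, DBU, MeCN) would give the aryldiazoacetate F5. Insertion of the rhodium carbenoid into the benzylic C–H bond of the ether with Rh2(S-PTTL)4 (dirhodium tetrakis[N-phthaloyl-(S)-tert-leucinate], toluene, −60 °C; the enantiomeric catalyst if the sense requires) would close the ring to the cis ester F6. Epimerisation at C3 (NaOMe, MeOH) would give the trans ester F7, reduction (LiBH4, THF) the primary alcohol F8, and silylation (TBSCl, imidazole, CH2Cl2) compound 17.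

2. Step 4. The acid may strip the silyl ether; the benzylic cation may undergo a hydride shift to the arylacetaldehyde, which closes to a benzofuran; and the β-oxygen may slow ionisation so that the substitution stalls. The fallback sets out from 4 and returns at 5 without any acid. Mitsunobu thioetherification of 4 (4-methylbenzenethiol, PPh3, DIAD, THF, 0 °C) would give the benzylic aryl sulfide F9, and oxidation at sulfur (mCPBA, 2.2 equiv, CH2Cl2, 0 °C) would give sulfone 5.

3. Step 11. Oxidative addition to the electron-rich C5 bromide may be slow enough for the phosphine-free catalyst to precipitate as palladium black, and β-hydride elimination may turn toward the acetal carbon and deliver the saturated 3-arylpropanoate. The fallback sets out from 17 and returns at 20 by way of the ester oxidation level. Heck coupling of 17 with methyl acrylate (Pd(OAc)2, P(o-tol)3, Et3N, DMF, 100 °C) would give the methyl (E)-cinnamate F10, reduction (iBu2AlH, CH2Cl2, −78 °C) the allylic alcohol F11, and allylic oxidation (MnO2, CH2Cl2, rt) enal 20.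

**Further compounds**

F1 | step 10 | 5-bromo-1-methoxy-2-{[3-methoxy-4-(methoxymethoxy)phenyl]methoxy}-3-vinylbenzene | COCOc1ccc(COc2c(OC)cc(Br)cc2C=C)cc1OC
F2 | step 10 | 2-(5-bromo-3-methoxy-2-{[3-methoxy-4-(methoxymethoxy)phenyl]methoxy}phenyl)ethanol | COCOc1ccc(COc2c(OC)cc(Br)cc2CCO)cc1OC
F3 | step 10 | 2-(5-bromo-3-methoxy-2-{[3-methoxy-4-(methoxymethoxy)phenyl]methoxy}phenyl)acetic acid | COCOc1ccc(COc2c(OC)cc(Br)cc2CC(=O)O)cc1OC
F4 | step 10 | methyl 2-(5-bromo-3-methoxy-2-{[3-methoxy-4-(methoxymethoxy)phenyl]methoxy}phenyl)acetate | COCOc1ccc(COc2c(OC)cc(Br)cc2CC(=O)OC)cc1OC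
F5 | step 10 | methyl 2-(5-bromo-3-methoxy-2-{[3-methoxy-4-(methoxymethoxy)phenyl]methoxy}phenyl)-2-diazoacetate | COCOc1ccc(COc2c(OC)cc(Br)cc2C(=[N+]=[N-])C(=O)OC)cc1OC
F6 | step 10 | methyl (2R,3S)-5-bromo-7-methoxy-2-[3-methoxy-4-(methoxymethoxy)phenyl]-2,3-dihydro-1-benzofuran-3-carboxylate (cis) | COc1cc([C@@H]2Oc3c(OC)cc(Br)cc3[C@@H]2C(=O)OC)ccc1OCOC
F7 | step 10 | methyl (2R,3R)-5-bromo-7-methoxy-2-[3-methoxy-4-(methoxymethoxy)phenyl]-2,3-dihydro-1-benzofuran-3-carboxylate (trans) | COc1cc([C@@H]2Oc3c(OC)cc(Br)cc3[C@H]2C(=O)OC)ccc1OCOC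
F8 | step 10 | [(2R,3S)-5-bromo-7-methoxy-2-[3-methoxy-4-(methoxymethoxy)phenyl]-2,3-dihydro-1-benzofuran-3-yl]methanol | COc1cc([C@@H]2Oc3c(OC)cc(Br)cc3[C@H]2CO)ccc1OCOC
F9 | step 4 | 4-bromo-2-[2-(tert-butyldimethylsilyloxy)-1-(4-methylphenylsulfanyl)ethyl]-6-methoxyphenol (racemic) | COc1cc(Br)cc(C(CO[Si](C)(C)C(C)(C)C)Sc2ccc(C)cc2)c1O
F10 | step 11 | methyl (E)-3-[(2R,3S)-3-[(tert-butyldimethylsilyloxy)methyl]-7-methoxy-2-[3-methoxy-4-(methoxymethoxy)phenyl]-2,3-dihydro-1-benzofuran-5-yl]prop-2-enoate | COc1cc([C@@H]2Oc3c(OC)cc(/C=C/C(=O)OC)cc3[C@H]2CO[Si](C)(C)C(C)(C)C)ccc1OCOC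
F11 | step 11 | (E)-3-[(2R,3S)-3-[(tert-butyldimethylsilyloxy)methyl]-7-methoxy-2-[3-methoxy-4-(methoxymethoxy)phenyl]-2,3-dihydro-1-benzofuran-5-yl]prop-2-en-1-ol | COc1cc([C@@H]2Oc3c(OC)cc(/C=C/CO)cc3[C@H]2CO[Si](C)(C)C(C)(C)C)ccc1OCOC
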